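**Plan** (labels follow the cyclodeca[b]furan numbering of the target: O1, C2 lactone carbonyl, C3 methylene carbon, C3a, C4 acyloxy carbon, C5, C6 ester-bearing olefin carbon, C7 olefin CH, C8, C9, C10 hydroxymethyl carbon, C11, C11a; precursors keep these labels)
1. Cuts: C7–C8 (sp2–sp3, closes the ten-membered ring), the O4 acyl group, C3=CH2, C4–C5 (propargylation), C3a–C11a with O1–C2 (aldol/lactonisation), and the C10–C11 bond to a malonate carbon.
2. Enabling feature: O4 and the enoate β-carbon C7 are 1,4-related through C5–C6, so they can be tied into a five-membered 4,5-dihydrofuran-3-carboxylate (ring O4–C4–C5–C6=C7). Its C7–O bond serves as the leaving group and the ring fixes the olefin geometry; C8 is a plain CH2 reachable by hydroboration of a C8=C9 vinyl group.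
3. Forward order: C8–C11a aldehyde → auxiliary syn-aldol and lactonisation (γ-lactone) → propargylation at C4 → alkynol cycloisomerisation and C6 acylation (oxolene helper ring) → one-pot hydroboration/nickel ring-opening macrocyclisation (carbocycle closes as the oxolene opens) → O4 acylation, methylenation, deprotection.
4. Stereochemistry: C10 from ligand-controlled iridium allylic alkylation; C3a/C11a from the thiazolidinethione syn-aldol; C4 from catalyst-controlled allenylboration; 6E from stereoretentive C–O to C–C exchange on the cis oxolene; the side chain from (2S)-2-methylbutanoic anhydride.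
5. Helpers and their removal: the oxolene ring (opened in the key step), the C3 phosphonate as masked methylene (step 15), the 4-methoxybenzyl ether (step 16).

Key step: step 13

Assumption: the enantiomers of the phosphoramidite ligand (step 3) and of the phosphoric acid (step 9) are named by analogy with their usual sense of induction; should one induce the opposite sense, its mirror image is used.

Step 1
Reactants: 1 (E)-but-2-ene-1,4-diol; 2 4-methoxybenzyl chloride
Product: 3 (E)-4-[(4-methoxybenzyl)oxy]but-2-en-1-ol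
Conditions: NaH (1 equiv), 1 (3 equiv), THF/DMF, 0 °C; then 2, Bu4NI (cat.), rt
Reagents that add atoms: 4-methoxybenzyl chloride, COc1ccc(CCl)cc1
Why: Williamson etherification, in which the excess of diol should favour the mono-ether.

Step 2
Reactants: 3 (E)-4-[(4-methoxybenzyl)oxy]but-2-en-1-ol; 4 methyl chloroformate
Product: 5 (E)-4-[(4-methoxybenzyl)oxy]but-2-en-1-yl methyl carbonate
Conditions: pyridine, CH2Cl2, 0 °C
Reagents that add atoms: methyl chloroformate, COC(=O)Cl
Why: O-acylation of the allylic alcohol installs the carbonate leaving group for allylic substitution.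

Step 3
Reactants: 5 (E)-4-[(4-methoxybenzyl)oxy]but-2-en-1-yl methyl carbonate; 6 dimethyl malonate
Product: 7 dimethyl 2-[(2S)-1-[(4-methoxybenzyl)oxy]but-3-en-2-yl]propanedioate
Conditions: [Ir(cod)Cl]2 (2 mol %), (Ra,R,R)-BINOL-derived N,N-bis(1-phenylethyl)phosphoramidite (4 mol %), TBD (8 mol %), THF, rt
Reagents that add atoms: dimethyl malonate, COC(=O)CC(=O)OC
Why: Iridium-catalysed asymmetric allylic alkylation (Tsuji–Trost type), in which the cyclometalated iridium–phosphoramidite complex ionises the carbonate and directs the malonate (deprotonated by the methoxide released on decarboxylation) to the substituted allyl terminus, so the branched product should form with the ligand setting C10.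

Step 4
Reactants: 7 dimethyl 2-[(2S)-1-[(4-methoxybenzyl)oxy]but-3-en-2-yl]propanedioate
Product: 8 methyl (3R)-3-{[(4-methoxybenzyl)oxy]methyl}pent-4-enoate
Conditions: NaCl, H2O, DMSO, 150 °C
Reagents that add atoms: none
Why: Krapcho dealkoxycarbonylation, in which chloride demethylates one ester and the carboxylate decarboxylates without touching the stereocentre.

Step 5
Reactants: 8 methyl (3R)-3-{[(4-methoxybenzyl)oxy]methyl}pent-4-enoate
Product: 9 (3R)-3-{[(4-methoxybenzyl)oxy]methyl}pent-4-enal
Conditions: iBu2AlH (1.1 equiv), CH2Cl2, −78 °C; Rochelle salt work-up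
Reagents that add atoms: none
Why: Partial ester reduction through the tetrahedral aluminium hemiacetal, which is stable at −78 °C and should release the aldehyde only on work-up.

Step 6
Reactants: 10 (4S)-4-benzyl-1,3-thiazolidine-2-thione; 11 methyl 4-chloro-4-oxobutanoate
Product: 12 methyl 4-[(4S)-4-benzyl-2-thioxo-1,3-thiazolidin-3-yl]-4-oxobutanoate
Conditions: Et3N, DMAP (cat.), CH2Cl2, 0 °C
Reagents that add atoms: methyl 4-chloro-4-oxobutanoate, COC(=O)CCC(=O)Cl
Why: N-acylation of the auxiliary by the acid chloride gives the succinate donor for the aldol reaction.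

Step 7
Reactants: 12 methyl 4-[(4S)-4-benzyl-2-thioxo-1,3-thiazolidin-3-yl]-4-oxobutanoate; 9 (3R)-3-{[(4-methoxybenzyl)oxy]methyl}pent-4-enal
Product: 14 (4S)-4-benzyl-3-{[(2R,3S)-2-[(2R)-2-{[(4-methoxybenzyl)oxy]methyl}but-3-en-1-yl]-5-oxooxolan-3-yl]carbonyl}-1,3-thiazolidine-2-thione, via syn-aldol adduct 13 (not isolated)
Conditions: 12, TiCl4 (1.05 equiv), iPr2NEt (1.1 equiv), NMP (1 equiv), CH2Cl2, −78 °C; then 9, −78 → 0 °C; then PPTS (cat.), CH2Cl2, rt
Reagents that add atoms: none
Why: Titanium-enolate syn-aldol of an N-acylthiazolidinethione, in which soft enolisation gives the Z-enolate that should add through the non-chelated Zimmerman–Traxler chair on the face opposite the benzyl group (setting C3a and C11a), after which acid closes the γ-lactone by acyl substitution at the methyl ester with its two substituents trans.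

Step 8
Reactants: 14 (4S)-4-benzyl-3-{[(2R,3S)-2-[(2R)-2-{[(4-methoxybenzyl)oxy]methyl}but-3-en-1-yl]-5-oxooxolan-3-yl]carbonyl}-1,3-thiazolidine-2-thione
Product: 15 (2R,3S)-2-[(2R)-2-{[(4-methoxybenzyl)oxy]methyl}but-3-en-1-yl]-5-oxooxolane-3-carbaldehyde
Conditions: iBu2AlH (1.1 equiv), CH2Cl2, −78 °C, short reaction time
Reagents that add atoms: none
Why: Reductive cleavage of the activated N-acylthiazolidinethione, in which hydride addition gives a stable tetrahedral aluminate that collapses to the aldehyde on work-up and the imide should react faster than the lactone with one equivalent at low temperature.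

Step 9
Reactants: 15 (2R,3S)-2-[(2R)-2-{[(4-methoxybenzyl)oxy]methyl}but-3-en-1-yl]-5-oxooxolane-3-carbaldehyde; 16 4,4,5,5-tetramethyl-2-(propa-1,2-dien-1-yl)-1,3,2-dioxaborolane
Product: 17 (4R,5R)-4-[(1R)-1-hydroxybut-3-yn-1-yl]-5-[(2R)-2-{[(4-methoxybenzyl)oxy]methyl}but-3-en-1-yl]oxolan-2-one
Conditions: 16 (1.5 equiv), (R)-TRIP [(R)-3,3'-bis(2,4,6-triisopropylphenyl)-1,1'-binaphthalene-2,2'-diyl hydrogen phosphate] (10 mol %), 4 Å MS, toluene, 0 °C
Reagents that add atoms: allenylboronic acid pinacol ester, C=C=CB1OC(C)(C)C(C)(C)O1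
Why: Brønsted-acid-catalysed allenylboration (propargylation) through a cyclic six-membered SE2' transition state, in which the chiral phosphate hydrogen-bonded to a boronate oxygen selects the aldehyde face and should set C4 under catalyst control without base that could epimerise C3a.

Step 10
Reactants: 17 (4R,5R)-4-[(1R)-1-hydroxybut-3-yn-1-yl]-5-[(2R)-2-{[(4-methoxybenzyl)oxy]methyl}but-3-en-1-yl]oxolan-2-one
Product: 18 (4R,5R)-4-[(2R)-2,3-dihydrofuran-2-yl]-5-[(2R)-2-{[(4-methoxybenzyl)oxy]methyl}but-3-en-1-yl]oxolan-2-one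
Conditions: Mo(CO)6 (0.3 equiv), Et3N, Et2O, hν (350 nm), rt
Reagents that add atoms: none
Why: Alkynol cycloisomerisation, in which the terminal alkyne rearranges to a molybdenum vinylidene, the C4 hydroxyl attacks its electrophilic carbon (endo closure of the five-membered ring) and protodemetalation should give the cyclic enol ether with C4 untouched.

Step 11
Reactants: 18 (4R,5R)-4-[(2R)-2,3-dihydrofuran-2-yl]-5-[(2R)-2-{[(4-methoxybenzyl)oxy]methyl}but-3-en-1-yl]oxolan-2-one; 19 diethyl chlorophosphate
Product: 21 diethyl [(4R,5R)-4-[(2R)-2,3-dihydrofuran-2-yl]-5-[(2R)-2-{[(4-methoxybenzyl)oxy]methyl}but-3-en-1-yl]-2-oxooxolan-3-yl]phosphonate (both C3 epimers), via enol phosphate 20 (not isolated)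
Conditions: LiN(iPr)2 (1.1 equiv), THF, −78 °C; 19; then LiN(iPr)2 (2.2 equiv), −78 → 0 °C; AcOH
Reagents that add atoms: diethyl chlorophosphate, CCOP(=O)(Cl)OCC
Why: Vinyl phosphate–phosphonate rearrangement, in which the lactone enolate is O-phosphorylated and excess amide base induces the 1,3-shift of phosphorus from oxygen to carbon, driven by the stabilised phosphonate anion; the new C3 centre is lost again in step 15.

Step 12
Reactants: 21 diethyl [(4R,5R)-4-[(2R)-2,3-dihydrofuran-2-yl]-5-[(2R)-2-{[(4-methoxybenzyl)oxy]methyl}but-3-en-1-yl]-2-oxooxolan-3-yl]phosphonate; 22 trichloroacetyl chloride; 23 methanol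
Product: 25 methyl (5R)-5-[(2R,3R)-4-(diethoxyphosphoryl)-2-[(2R)-2-{[(4-methoxybenzyl)oxy]methyl}but-3-en-1-yl]-5-oxooxolan-3-yl]-4,5-dihydrofuran-3-carboxylate (both epimers at the phosphorus-bearing carbon), via trichloromethyl ketone 24 (not isolated)
Conditions: 22, pyridine, CH2Cl2, 0 °C → rt; then 23, NaHCO3, 50 °C
Reagents that add atoms: trichloroacetyl chloride, O=C(Cl)C(Cl)(Cl)Cl; methanol, CO
Why: Electrophilic acylation of the enol ether at its nucleophilic β-carbon (C6) followed by loss of the proton should give the trichloromethyl ketone, which methanol cleaves in a haloform-type acyl substitution to the methyl ester under conditions too weakly basic to ionise the phosphonate.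

Step 13
Reactants: 25 methyl (5R)-5-[(2R,3R)-4-(diethoxyphosphoryl)-2-[(2R)-2-{[(4-methoxybenzyl)oxy]methyl}but-3-en-1-yl]-5-oxooxolan-3-yl]-4,5-dihydrofuran-3-carboxylate
Product: 27 methyl (3aR,4R,6E,10S,11aR)-3-(diethoxyphosphoryl)-4-hydroxy-10-{[(4-methoxybenzyl)oxy]methyl}-2-oxo-2,3,3a,4,5,8,9,10,11,11a-decahydrocyclodeca[b]furan-6-carboxylate (both C3 epimers), via B-alkyl-9-BBN borane 26 (not isolated)
Conditions: 9-BBN-H (1.5 equiv), THF, rt; then Ni(cod)2 (15 mol %), IPr·HCl (30 mol %), CsF (3 equiv), toluene, 80 °C, syringe-pump addition (final 2 mM); aq. NH4Cl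
Reagents that add atoms: none
Why: Proposed new method: anti-Markovnikov hydroboration of the only unhindered monosubstituted olefin (C8=C9) should give the B-alkyl borane 26, after which zerovalent nickel bearing the N-heterocyclic carbene inserts into the C7–O bond of the 4,5-dihydrofuran-3-carboxylate (a cyclic β-alkoxyacrylate whose C(sp2)–O bond is activated by the conjugated ester and by coordination of its oxygen to boron), the tethered alkyl group passes from the fluoride-activated borane to nickel while the alkoxide passes to boron, and C(sp3)–C(sp2) reductive elimination forms C7–C8. The closest known reaction types are the nickel-catalysed alkoxy-to-alkyl exchange of enol ethers with B-alkyl-9-BBN reagents, the ring-opening insertion of zerovalent nickel into the C2–O bond of benzofurans and dihydrofurans, and the intramolecular B-alkyl Suzuki–Miyaura macrocyclisation. The ten-membered carbocycle closes in an endo mode at the trigonal carbon C7 (both olefin carbons become ring members) while the five-membered oxolene ring opens, so the macrocycle arises by a ring-opening cross-coupling and no acyclic stereodefined vinyl electrophile is needed. No new stereocentre is formed; the olefin geometry is controlled by the oxolene ring, in which O and C5 are cis across C6=C7, so stereoretentive replacement of O by C8 places C8 cis to C5 and trans to the ester, which is the 6E, ring-cis geometry that the ten-membered ring also favours. The step needs chemoselective hydroboration (the push–pull enol-ether olefin and the lactone are inert to 9-BBN-H), site-selective C–O activation (the lactone and benzylic C–O bonds lack the vinylogous activation) and cyclisation over oligomerisation, which slow addition at high dilution and preorganisation by the trans-lactone and the cis-olefinic oxolene should secure. The methylene group is kept masked as the phosphonate because an α-methylene lactone would compete for the borane and for nickel.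

Step 14
Reactants: 27 methyl (3aR,4R,6E,10S,11aR)-3-(diethoxyphosphoryl)-4-hydroxy-10-{[(4-methoxybenzyl)oxy]methyl}-2-oxo-2,3,3a,4,5,8,9,10,11,11a-decahydrocyclodeca[b]furan-6-carboxylate; 28 (2S)-2-methylbutanoic anhydride
Product: 29 methyl (3aS,4R,6E,10S,11aR)-3-(diethoxyphosphoryl)-10-{[(4-methoxybenzyl)oxy]methyl}-4-{[(2S)-2-methylbutanoyl]oxy}-2-oxo-2,3,3a,4,5,8,9,10,11,11a-decahydrocyclodeca[b]furan-6-carboxylate (both C3 epimers)
Conditions: 28 (1.5 equiv), Et3N, DMAP (cat.), CH2Cl2, 0 °C
Reagents that add atoms: (2S)-2-methylbutanoic anhydride, CC[C@H](C)C(=O)OC(=O)[C@@H](C)CC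
Why: Nucleophile-catalysed acylation (acylpyridinium transfer) of the secondary alcohol, which should also block its lactonisation onto the C6 ester; the anhydride brings the (S) centre, which is not enolised under these conditions.

Step 15
Reactants: 29 methyl (3aS,4R,6E,10S,11aR)-3-(diethoxyphosphoryl)-10-{[(4-methoxybenzyl)oxy]methyl}-4-{[(2S)-2-methylbutanoyl]oxy}-2-oxo-2,3,3a,4,5,8,9,10,11,11a-decahydrocyclodeca[b]furan-6-carboxylate; 30 formaldehyde
Product: 31 methyl (3aS,4R,6E,10S,11aR)-10-{[(4-methoxybenzyl)oxy]methyl}-3-methylidene-4-{[(2S)-2-methylbutanoyl]oxy}-2-oxo-2,3,3a,4,5,8,9,10,11,11a-decahydrocyclodeca[b]furan-6-carboxylate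
Conditions: 30 (37% aq.), K2CO3, THF, 0 °C → rt
Reagents that add atoms: formaldehyde, C=O
Why: Horner–Wadsworth–Emmons olefination of the phosphonate anion with formaldehyde under mild carbonate conditions that should leave the other esters and the enolisable acyl stereocentre untouched.

Step 16
Reactants: 31 methyl (3aS,4R,6E,10S,11aR)-10-{[(4-methoxybenzyl)oxy]methyl}-3-methylidene-4-{[(2S)-2-methylbutanoyl]oxy}-2-oxo-2,3,3a,4,5,8,9,10,11,11a-decahydrocyclodeca[b]furan-6-carboxylate
Product: 32 methyl (3aS,4R,6E,10S,11aR)-10-(hydroxymethyl)-3-methylidene-4-{[(2S)-2-methylbutanoyl]oxy}-2-oxo-2,3,3a,4,5,8,9,10,11,11a-decahydrocyclodeca[b]furan-6-carboxylate (CNP0141952.2)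
Conditions: DDQ, CH2Cl2/pH 7 buffer, 0 °C
Reagents that add atoms: none
Why: Oxidative cleavage of the 4-methoxybenzyl ether through the benzylic oxocarbenium ion and its hydrolysis, to which the electron-poor olefins and the esters should be inert.

**Compound list**
1 | (E)-but-2-ene-1,4-diol | OC/C=C/CO | starting material
2 | 4-methoxybenzyl chloride | COc1ccc(CCl)cc1 | starting material
3 | (E)-4-[(4-methoxybenzyl)oxy]but-2-en-1-ol | OC/C=C/COCc1ccc(OC)cc1 | intermediate
4 | methyl chloroformate | COC(=O)Cl | starting material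
5 | (E)-4-[(4-methoxybenzyl)oxy]but-2-en-1-yl methyl carbonate | COC(=O)OC/C=C/COCc1ccc(OC)cc1 | intermediate
6 | dimethyl malonate | COC(=O)CC(=O)OC | starting material
7 | dimethyl 2-[(2S)-1-[(4-methoxybenzyl)oxy]but-3-en-2-yl]propanedioate | COC(=O)C(C(=O)OC)[C@@H](COCc1ccc(OC)cc1)C=C | intermediate
8 | methyl (3R)-3-{[(4-methoxybenzyl)oxy]methyl}pent-4-enoate | COC(=O)C[C@@H](COCc1ccc(OC)cc1)C=C | intermediate
9 | (3R)-3-{[(4-methoxybenzyl)oxy]methyl}pent-4-enal | O=CC[C@@H](COCc1ccc(OC)cc1)C=C | intermediate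
10 | (4S)-4-benzyl-1,3-thiazolidine-2-thione | S=C1SC[C@H](Cc2ccccc2)N1 | starting material
11 | methyl 4-chloro-4-oxobutanoate | COC(=O)CCC(=O)Cl | starting material
12 | methyl 4-[(4S)-4-benzyl-2-thioxo-1,3-thiazolidin-3-yl]-4-oxobutanoate | COC(=O)CCC(=O)N1C(=S)SC[C@@H]1Cc1ccccc1 | intermediate
13 | syn-aldol adduct, methyl (3S,4R,6R)-3-{[(4S)-4-benzyl-2-thioxo-1,3-thiazolidin-3-yl]carbonyl}-4-hydroxy-6-{[(4-methoxybenzyl)oxy]methyl}oct-7-enoate | COC(=O)C[C@H](C(=O)N1C(=S)SC[C@@H]1Cc1ccccc1)[C@H](O)C[C@@H](COCc1ccc(OC)cc1)C=C | intermediate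
14 | (4S)-4-benzyl-3-{[(2R,3S)-2-[(2R)-2-{[(4-methoxybenzyl)oxy]methyl}but-3-en-1-yl]-5-oxooxolan-3-yl]carbonyl}-1,3-thiazolidine-2-thione (trans-lactone) | O=C1C[C@H](C(=O)N2C(=S)SC[C@@H]2Cc2ccccc2)[C@@H](C[C@@H](COCc2ccc(OC)cc2)C=C)O1 | intermediate
15 | (2R,3S)-2-[(2R)-2-{[(4-methoxybenzyl)oxy]methyl}but-3-en-1-yl]-5-oxooxolane-3-carbaldehyde | O=C1C[C@H](C=O)[C@@H](C[C@@H](COCc2ccc(OC)cc2)C=C)O1 | intermediate
16 | 4,4,5,5-tetramethyl-2-(propa-1,2-dien-1-yl)-1,3,2-dioxaborolane (allenylboronic acid pinacol ester) | C=C=CB1OC(C)(C)C(C)(C)O1 | starting material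
17 | (4R,5R)-4-[(1R)-1-hydroxybut-3-yn-1-yl]-5-[(2R)-2-{[(4-methoxybenzyl)oxy]methyl}but-3-en-1-yl]oxolan-2-one | O=C1C[C@H]([C@H](O)CC#C)[C@@H](C[C@@H](COCc2ccc(OC)cc2)C=C)O1 | intermediate
18 | (4R,5R)-4-[(2R)-2,3-dihydrofuran-2-yl]-5-[(2R)-2-{[(4-methoxybenzyl)oxy]methyl}but-3-en-1-yl]oxolan-2-one | O=C1C[C@H]([C@H]2CC=CO2)[C@@H](C[C@@H](COCc3ccc(OC)cc3)C=C)O1 | intermediate
19 | diethyl chlorophosphate | CCOP(=O)(Cl)OCC | starting material
20 | enol phosphate of 18, diethyl (4R,5R)-4-[(2R)-2,3-dihydrofuran-2-yl]-5-[(2R)-2-{[(4-methoxybenzyl)oxy]methyl}but-3-en-1-yl]-4,5-dihydrofuran-2-yl phosphate | CCOP(=O)(OCC)OC1=C[C@H]([C@H]2CC=CO2)[C@@H](C[C@@H](COCc3ccc(OC)cc3)C=C)O1 | intermediate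
21 | diethyl [(4R,5R)-4-[(2R)-2,3-dihydrofuran-2-yl]-5-[(2R)-2-{[(4-methoxybenzyl)oxy]methyl}but-3-en-1-yl]-2-oxooxolan-3-yl]phosphonate (both C3 epimers) | O=C1C(P(=O)(OCC)OCC)[C@H]([C@H]2CC=CO2)[C@@H](C[C@@H](COCc3ccc(OC)cc3)C=C)O1 | intermediate
22 | trichloroacetyl chloride | O=C(Cl)C(Cl)(Cl)Cl | starting material
23 | methanol | CO | starting material
24 | trichloromethyl ketone, diethyl [(4R,5R)-5-[(2R)-2-{[(4-methoxybenzyl)oxy]methyl}but-3-en-1-yl]-2-oxo-4-[(2R)-4-(trichloroacetyl)-2,3-dihydrofuran-2-yl]oxolan-3-yl]phosphonate | O=C1C(P(=O)(OCC)OCC)[C@H]([C@H]2CC(C(=O)C(Cl)(Cl)Cl)=CO2)[C@@H](C[C@@H](COCc3ccc(OC)cc3)C=C)O1 | intermediate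
25 | methyl (5R)-5-[(2R,3R)-4-(diethoxyphosphoryl)-2-[(2R)-2-{[(4-methoxybenzyl)oxy]methyl}but-3-en-1-yl]-5-oxooxolan-3-yl]-4,5-dihydrofuran-3-carboxylate (both epimers at the phosphorus-bearing carbon) | O=C1C(P(=O)(OCC)OCC)[C@H]([C@H]2CC(C(=O)OC)=CO2)[C@@H](C[C@@H](COCc3ccc(OC)cc3)C=C)O1 | intermediate
26 | B-alkyl-9-borabicyclo[3.3.1]nonane from hydroboration of the vinyl group of 25 (boron on the terminal carbon, future C8) | O=C1C(P(=O)(OCC)OCC)[C@H]([C@H]2CC(C(=O)OC)=CO2)[C@@H](C[C@@H](COCc3ccc(OC)cc3)CCB3C4CCCC3CCC4)O1 | intermediate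
27 | methyl (3aR,4R,6E,10S,11aR)-3-(diethoxyphosphoryl)-4-hydroxy-10-{[(4-methoxybenzyl)oxy]methyl}-2-oxo-2,3,3a,4,5,8,9,10,11,11a-decahydrocyclodeca[b]furan-6-carboxylate (both C3 epimers) | CCOP(=O)(OCC)C1C(=O)O[C@@H]2C[C@@H](COCc3ccc(OC)cc3)CC/C=C(/C(=O)OC)C[C@@H](O)[C@@H]12 | intermediate
28 | (2S)-2-methylbutanoic anhydride | CC[C@H](C)C(=O)OC(=O)[C@@H](C)CC | starting material
29 | methyl (3aS,4R,6E,10S,11aR)-3-(diethoxyphosphoryl)-10-{[(4-methoxybenzyl)oxy]methyl}-4-{[(2S)-2-methylbutanoyl]oxy}-2-oxo-2,3,3a,4,5,8,9,10,11,11a-decahydrocyclodeca[b]furan-6-carboxylate (both C3 epimers) | CCOP(=O)(OCC)C1C(=O)O[C@@H]2C[C@@H](COCc3ccc(OC)cc3)CC/C=C(/C(=O)OC)C[C@@H](OC(=O)[C@@H](C)CC)[C@@H]12 | intermediate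
30 | formaldehyde | C=O | starting material
31 | methyl (3aS,4R,6E,10S,11aR)-10-{[(4-methoxybenzyl)oxy]methyl}-3-methylidene-4-{[(2S)-2-methylbutanoyl]oxy}-2-oxo-2,3,3a,4,5,8,9,10,11,11a-decahydrocyclodeca[b]furan-6-carboxylate | C=C1C(=O)O[C@@H]2C[C@@H](COCc3ccc(OC)cc3)CC/C=C(/C(=O)OC)C[C@@H](OC(=O)[C@@H](C)CC)[C@@H]12 | intermediate
32 | methyl (3aS,4R,6E,10S,11aR)-10-(hydroxymethyl)-3-methylidene-4-{[(2S)-2-methylbutanoyl]oxy}-2-oxo-2,3,3a,4,5,8,9,10,11,11a-decahydrocyclodeca[b]furan-6-carboxylate (CNP0141952.2) | C=C1C(=O)O[C@@H]2C[C@@H](CO)CC/C=C(/C(=O)OC)C[C@@H](OC(=O)[C@@H](C)CC)[C@@H]12 | target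

**Step count and risks**
Total step count: 16. Longest linear sequence: 15 steps (steps 1–5 and 7–16; step 6 is a one-step side branch).

Most likely to fail, first: step 13. Insertion of nickel into the vinylogous C–O bond may be slow, so that β-hydride elimination of the alkylnickel intermediate and intermolecular coupling outrun ring closure, and the liberated alkoxide may transesterify onto the neighbouring methyl ester. The fallback uses known radical and elimination chemistry in place of cross-coupling; it sets out from 25 and returns at 27. Hydroboration–oxidation (9-BBN-H; then NaBO3) should give the primary alcohol F1, and Appel iodination (I2, PPh3, imidazole) the primary iodide F2. Tin-hydride radical macrocyclisation (Bu3SnH, AIBN, benzene, 80 °C, slow addition), in which the C8 radical adds to the oxygen-bearing β-carbon C7 as in the established radical cyclisations of β-alkoxyacrylates, should give the bridged oxolane ester F3. E1cB opening of F3 with KN(SiMe3)2 (2.2 equiv, THF, −78 °C; the first equivalent parks the phosphonate as its anion) should expel the C4 alkoxide, regenerate the C6=C7 enoate and give 27.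

Second: step 9. Mismatched double stereodifferentiation may give poor facial selectivity at C4, and enolisation of the aldehyde may epimerise C3a. The fallback replaces catalyst control by separation and inversion; it sets out from 15 and returns at 17. Zinc-mediated Barbier propargylation (Zn, propargyl bromide, THF/aq. NH4Cl) should give 17 together with the C4-epimeric alcohol F4, which is separated by chromatography. F4 is recycled by Mitsunobu inversion (4-nitrobenzoic acid, PPh3, DIAD) to the inverted 4-nitrobenzoate F5 and methanolysis (K2CO3, MeOH) to 17.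

Third: step 8. Hydride may attack the lactone carbonyl in competition with the imide, and the aldehyde may be over-reduced. The fallback reduces through and re-oxidises; it sets out from 14 and returns at 15. NaBH4 (THF/H2O, 0 °C), which cleaves N-acylthiazolidinethiones but leaves γ-lactones alone, should give the primary alcohol F6, and Dess–Martin periodinane oxidation should then give 15.

**Further compounds**
F1 | step 13 | primary alcohol from 25 (vinyl group converted into CH2CH2OH) | O=C1C(P(=O)(OCC)OCC)[C@H]([C@H]2CC(C(=O)OC)=CO2)[C@@H](C[C@@H](COCc3ccc(OC)cc3)CCO)O1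
F2 | step 13 | primary iodide corresponding to F1 | O=C1C(P(=O)(OCC)OCC)[C@H]([C@H]2CC(C(=O)OC)=CO2)[C@@H](C[C@@H](COCc3ccc(OC)cc3)CCI)O1
F3 | step 13 | bridged oxolane ester (C7–C8 bond formed, O4 still bonded to C7, C6 and C7 saturated) | CCOP(=O)(OCC)C1C(=O)O[C@@H]2C[C@@H](COCc4ccc(OC)cc4)CCC3C(C(=O)OC)C[C@@H](O3)[C@@H]12
F4 | step 9 | (4R,5R)-4-[(1S)-1-hydroxybut-3-yn-1-yl]-5-[(2R)-2-{[(4-methoxybenzyl)oxy]methyl}but-3-en-1-yl]oxolan-2-one (C4 epimer of 17) | O=C1C[C@H]([C@@H](O)CC#C)[C@@H](C[C@@H](COCc2ccc(OC)cc2)C=C)O1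
F5 | step 9 | 4-nitrobenzoate ester of 17 (carbinol configuration as in 17) | O=C1C[C@H]([C@H](OC(=O)c2ccc(cc2)[N+](=O)[O-])CC#C)[C@@H](C[C@@H](COCc2ccc(OC)cc2)C=C)O1
F6 | step 8 | (4R,5R)-4-(hydroxymethyl)-5-[(2R)-2-{[(4-methoxybenzyl)oxy]methyl}but-3-en-1-yl]oxolan-2-one | O=C1C[C@H](CO)[C@@H](C[C@@H](COCc2ccc(OC)cc2)C=C)O1
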